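## Retrosynthetic overview

1. Locants: the furofuran carbons are C7 (bears ring B), C8, C9H2 and C7' (bears ring C of the benzofuran), C8', C9'H2. Ring E is O–C7–C8–C8'–C9' and ring F is O–C7'–C8'–C8–C9; rings A and D are the two guaiacyl rings. The ketone next to ring A is carried as a silylated carbinol and is oxidised only one step before global desilylation.
2. Ring F is traced back to its γ-lactone (C9 as C=O). Lactone → lactol → ether later removes that oxygen without touching the C9–O bond.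
3. Key disconnection. In ring F, C9 is a one-carbon branch on C8, and the neighbouring C8' carries the carbinol C7'–OH three atoms away from C9. Ring E plus C9 is therefore an oxan-4-one with C9 as the carbonyl between C8 and C8'. Photo-Wolff ring contraction of its 3-diazo derivative forms ring E (C8–C8' bond) and a ketene at C9, which the C7' hydroxyl captures to close ring F through the C9–O bond.
4. The oxanone comes from a D-proline-type anti aldol of oxan-4-one with the ring C/D aldehyde (sets C8', C7'), Saegusa oxidation, rhodium-catalysed conjugate addition of the ring A/B arylboronate (sets C7, trans to the C8' branch) and diazo transfer at C8.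
5. Fragments: the ring C/D aldehyde by enantioselective Rh-carbenoid C–H insertion (cis-dihydrobenzofuran); the ring A/B boronate by Evans syn aldol. Order of ring formation: dihydrofuran ring of the benzofuran → temporary oxanone → rings E and F together in the key step.

Key step: step 25

Assumption: the senses of induction of Rh2(R-PTTL)4 (step 6), the D-proline-derived tetrazole (step 19) and (S)-BINAP–rhodium (step 22) are taken from the closest simple substrates, and the enantiomeric catalyst is used if one proves opposite; compound 4 and the zinc reagent of step 11 are bought.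

Abbreviations in names: G = 3-methoxy-4-(triisopropylsilyloxy)phenyl. CD = (2S,3S)-3-[(tert-butyldiphenylsilyloxy)methyl]-2-G-7-methoxy-2,3-dihydro-1-benzofuran-5-yl. AB = 3-methoxy-4-(triisopropylsilyloxy)-5-[(1R,2S)-1-(tert-butyldimethylsilyloxy)-3-(tert-butyldiphenylsilyloxy)-1-G-propan-2-yl]phenyl.

## Ring C/D aldehyde

Step 1
Reactants: 1 vanillin
Product: 2 3-methoxy-4-(triisopropylsilyloxy)benzaldehyde
Conditions: TIPSCl, imidazole, DMF, rt
Reagents that add atoms: triisopropylsilyl chloride, CC(C)[Si](Cl)(C(C)C)C(C)C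
Why: O-silylation of the phenol gives an aryl silyl ether that should survive hydrides, amide bases and mild acid and is removed by fluoride at the end.

Step 2
Reactants: 2 3-methoxy-4-(triisopropylsilyloxy)benzaldehyde
Product: 3 [3-methoxy-4-(triisopropylsilyloxy)phenyl]methanol
Conditions: NaBH4, MeOH/THF, 0 °C
Reagents that add atoms: none
Why: Borohydride reduction of an aryl aldehyde to the benzylic alcohol.

Step 3
Reactants: 3 [3-methoxy-4-(triisopropylsilyloxy)phenyl]methanol; 4 3-bromo-4-hydroxy-5-methoxybenzonitrile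
Product: 5 3-bromo-5-methoxy-4-(G-methoxy)benzonitrile
Conditions: PPh3, DIAD, THF, 0 °C → rt
Reagents that add atoms: none
Why: Mitsunobu etherification of the acidic bromophenol with the primary benzylic alcohol under neutral conditions that leave the aryl silyl ether alone.

Step 4
Reactants: 5 3-bromo-5-methoxy-4-(G-methoxy)benzonitrile
Product: 6 methyl 2-[5-cyano-3-methoxy-2-(G-methoxy)phenyl]acetate
Conditions: BrZnCH2CO2Me (from methyl bromoacetate and Zn dust), Pd2(dba)3 (2.5 mol %), XPhos (10 mol %), THF, 60 °C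
Reagents that add atoms: (2-methoxy-2-oxoethyl)zinc bromide, COC(=O)C[Zn]Br
Why: Palladium-catalysed α-arylation of a Reformatsky reagent (Negishi-type coupling) replaces bromine by CH2CO2Me and tolerates the nitrile.

Step 5
Reactants: 6 methyl 2-[5-cyano-3-methoxy-2-(G-methoxy)phenyl]acetate
Product: 7 methyl 2-[5-cyano-3-methoxy-2-(G-methoxy)phenyl]-2-diazoacetate
Conditions: p-ABSA, DBU, MeCN, 0 °C → rt
Reagents that add atoms: 4-acetamidobenzenesulfonyl azide, CC(=O)Nc1ccc(cc1)S(=O)(=O)N=[N+]=[N-]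
Why: Regitz diazo transfer to the acidic arylacetate position.

Step 6
Reactants: 7 methyl 2-[5-cyano-3-methoxy-2-(G-methoxy)phenyl]-2-diazoacetate
Product: 8 methyl (2S,3R)-5-cyano-2-G-7-methoxy-2,3-dihydro-1-benzofuran-3-carboxylate (cis)
Conditions: Rh2(R-PTTL)4 (1 mol %), toluene, −60 °C
Reagents that add atoms: none
Why: Intramolecular C–H insertion of the rhodium carbenoid into the benzylic O–CH2 bond (enantioselective dihydrobenzofuran synthesis of the Hashimoto type) closes the dihydrofuran ring; the concerted insertion should give the cis C2/C3 relation under kinetic control, the chiral carboxylate ligands set the absolute sense, and the absence of base keeps C3 from epimerising to trans.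

Step 7
Reactants: 8 methyl (2S,3R)-5-cyano-2-G-7-methoxy-2,3-dihydro-1-benzofuran-3-carboxylate
Product: 9 (2S,3S)-2-G-3-(hydroxymethyl)-7-methoxy-2,3-dihydro-1-benzofuran-5-carbaldehyde
Conditions: i-Bu2AlH (4 equiv), CH2Cl2, −78 → −40 °C; aq. KNaC4H4O6
Reagents that add atoms: water, O
Why: Aluminium hydride reduction takes the ester to the primary alcohol and the nitrile to the aldimine, which hydrolyses to the aldehyde on work-up; the non-basic hydride should leave the cis C3 centre untouched.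

Step 8
Reactants: 9 (2S,3S)-2-G-3-(hydroxymethyl)-7-methoxy-2,3-dihydro-1-benzofuran-5-carbaldehyde
Product: 10 CD-carbaldehyde
Conditions: TBDPSCl, imidazole, CH2Cl2, rt
Reagents that add atoms: tert-butyl(chloro)diphenylsilane, CC(C)(C)[Si](Cl)(c1ccccc1)c1ccccc1
Why: Silylation of the primary alcohol with a group that outlasts the later selective removals of TES and TBS ethers.

## Ring A/B boronate

Step 9
Reactants: 11 4-bromo-2-methoxyphenol
Product: 12 4-bromo-2-iodo-6-methoxyphenol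
Conditions: NIS, TsOH (10 mol %), MeCN, 0 °C → rt
Reagents that add atoms: N-iodosuccinimide, O=C1CCC(=O)N1I
Why: Electrophilic aromatic iodination at the only free position ortho to the hydroxyl group.

Step 10
Reactants: 12 4-bromo-2-iodo-6-methoxyphenol
Product: 13 (4-bromo-2-iodo-6-methoxyphenoxy)triisopropylsilane
Conditions: TIPSCl, imidazole, DMF, 40 °C
Reagents that add atoms: triisopropylsilyl chloride, CC(C)[Si](Cl)(C(C)C)C(C)C
Why: O-silylation of the phenol.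

Step 11
Reactants: 13 (4-bromo-2-iodo-6-methoxyphenoxy)triisopropylsilane
Product: 14 tert-butyl 2-[5-bromo-3-methoxy-2-(triisopropylsilyloxy)phenyl]acetate
Conditions: BrZnCH2CO2t-Bu (THF solution), Pd2(dba)3 (2.5 mol %), XPhos (10 mol %), THF, rt
Reagents that add atoms: (2-tert-butoxy-2-oxoethyl)zinc bromide, CC(C)(C)OC(=O)C[Zn]Br
Why: Negishi-type α-arylation of the Reformatsky reagent; zerovalent palladium inserts into C–I much faster than into C–Br, so the bromide is kept for the later borylation.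

Step 12
Reactants: 14 tert-butyl 2-[5-bromo-3-methoxy-2-(triisopropylsilyloxy)phenyl]acetate
Product: 15 2-[5-bromo-3-methoxy-2-(triisopropylsilyloxy)phenyl]acetic acid
Conditions: TFA, CH2Cl2, 0 °C → rt
Reagents that add atoms: none
Why: Acidolysis of the tert-butyl ester (loss of isobutene) avoids a basic hydrolysis that could strip the aryl silyl ether.

Step 13
Reactants: 15 2-[5-bromo-3-methoxy-2-(triisopropylsilyloxy)phenyl]acetic acid; 16 (R)-4-benzyl-1,3-oxazolidin-2-one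
Product: 18 (4R)-4-benzyl-3-{2-[5-bromo-3-methoxy-2-(triisopropylsilyloxy)phenyl]acetyl}-1,3-oxazolidin-2-one, via mixed pivalic anhydride 17 (not isolated)
Conditions: PivCl, Et3N, THF, −20 °C; then 16, LiCl, rt
Reagents that add atoms: none
Why: N-acylation of the Evans oxazolidinone through the mixed anhydride (LiCl/Et3N variant, no strong base).

Step 14
Reactants: 18 (4R)-4-benzyl-3-{2-[5-bromo-3-methoxy-2-(triisopropylsilyloxy)phenyl]acetyl}-1,3-oxazolidin-2-one; 2 3-methoxy-4-(triisopropylsilyloxy)benzaldehyde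
Product: 20 (4R)-4-benzyl-3-[(2R,3R)-2-[5-bromo-3-methoxy-2-(triisopropylsilyloxy)phenyl]-3-G-3-hydroxypropanoyl]-1,3-oxazolidin-2-one, via dibutylboron Z-enolate 19 (not isolated)
Conditions: n-Bu2BOTf, i-Pr2NEt, CH2Cl2, −78 → 0 °C; then 2, −78 → 0 °C; pH 7 buffer, MeOH, H2O2, 0 °C
Reagents that add atoms: none
Why: Evans syn aldol addition: the Z boron enolate reacts through a chair transition state whose enolate face is fixed by the (R)-benzyl group of the auxiliary, which sets the carbon bearing ring B in the configuration the target needs and the adjacent carbinol carbon (later oxidised) as 3R.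

Step 15
Reactants: 20 (4R)-4-benzyl-3-[(2R,3R)-2-[5-bromo-3-methoxy-2-(triisopropylsilyloxy)phenyl]-3-G-3-hydroxypropanoyl]-1,3-oxazolidin-2-one
Product: 21 (1R,2S)-2-[5-bromo-3-methoxy-2-(triisopropylsilyloxy)phenyl]-1-G-propane-1,3-diol
Conditions: LiBH4, H2O (1.1 equiv), Et2O/THF, 0 °C
Reagents that add atoms: none
Why: Reductive cleavage of the N-acyl oxazolidinone gives the primary alcohol and returns the auxiliary without a base strong enough to epimerise the α-aryl centre.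

Step 16
Reactants: 21 (1R,2S)-2-[5-bromo-3-methoxy-2-(triisopropylsilyloxy)phenyl]-1-G-propane-1,3-diol
Product: 22 (1R,2S)-2-[5-bromo-3-methoxy-2-(triisopropylsilyloxy)phenyl]-3-(tert-butyldiphenylsilyloxy)-1-G-propan-1-ol
Conditions: TBDPSCl, imidazole, CH2Cl2, 0 °C
Reagents that add atoms: tert-butyl(chloro)diphenylsilane, CC(C)(C)[Si](Cl)(c1ccccc1)c1ccccc1
Why: Selective silylation of the primary hydroxyl over the hindered secondary benzylic one.

Step 17
Reactants: 22 (1R,2S)-2-[5-bromo-3-methoxy-2-(triisopropylsilyloxy)phenyl]-3-(tert-butyldiphenylsilyloxy)-1-G-propan-1-ol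
Product: 23 (1R,2S)-2-[5-bromo-3-methoxy-2-(triisopropylsilyloxy)phenyl]-1-(tert-butyldimethylsilyloxy)-3-(tert-butyldiphenylsilyloxy)-1-G-propane
Conditions: TBSOTf, 2,6-lutidine, CH2Cl2, −78 → 0 °C
Reagents that add atoms: tert-butyldimethylsilyl trifluoromethanesulfonate, CC(C)(C)[Si](C)(C)OS(=O)(=O)C(F)(F)F
Why: Silyl triflate silylation of the hindered secondary alcohol; this is the one alkyl silyl ether that buffered HF can later remove selectively.

Step 18
Reactants: 23 (1R,2S)-2-[5-bromo-3-methoxy-2-(triisopropylsilyloxy)phenyl]-1-(tert-butyldimethylsilyloxy)-3-(tert-butyldiphenylsilyloxy)-1-G-propane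
Product: 24 2-(AB)-4,4,5,5-tetramethyl-1,3,2-dioxaborolane
Conditions: B2pin2, PdCl2(dppf) (5 mol %), KOAc, 1,4-dioxane, 85 °C
Reagents that add atoms: bis(pinacolato)diboron, CC1(C)OB(OC1(C)C)B1OC(C)(C)C(C)(C)O1
Why: Miyaura borylation of the aryl bromide.

## Oxanone, key step and furofuran

Step 19
Reactants: 10 CD-carbaldehyde; 25 oxan-4-one (tetrahydro-4H-pyran-4-one)
Product: 26 (3R)-3-[(S)-hydroxy(CD)methyl]oxan-4-one
Conditions: (R)-5-(pyrrolidin-2-yl)-1H-tetrazole (20 mol %), 25 (10 equiv), DMSO, rt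
Reagents that add atoms: none
Why: Enamine-catalysed direct aldol addition (proline-type catalysis, Houk–List transition state): the acidic tetrazole directs the aldehyde to one enamine face, which should give the anti adduct with C8' R and C7' S, the mirror image of the well-documented outcome of the L-series catalyst with this ketone, and the excess of cheap ketone drives the addition to the electron-rich aldehyde.

Step 20
Reactants: 26 (3R)-3-[(S)-hydroxy(CD)methyl]oxan-4-one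
Product: 27 (3R)-3-[(S)-(CD)(triethylsilyloxy)methyl]oxan-4-one
Conditions: TESCl, imidazole, DMF, 0 °C → rt
Reagents that add atoms: chlorotriethylsilane, CC[Si](Cl)(CC)CC
Why: Silylation of the aldol hydroxyl blocks retro-aldol cleavage and β-elimination in the enolisation steps that follow.

Step 21
Reactants: 27 (3R)-3-[(S)-(CD)(triethylsilyloxy)methyl]oxan-4-one
Product: 29 (5R)-5-[(S)-(CD)(triethylsilyloxy)methyl]-2,3-dihydro-4H-pyran-4-one, via trimethylsilyl enol ether 28 (not isolated)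
Conditions: LiN(i-Pr)2, TMSCl, THF, −78 °C; then Pd(OAc)2 (1.05 equiv), MeCN, rt
Reagents that add atoms: none
Why: Saegusa–Ito oxidation: kinetic deprotonation takes the unhindered CH2 (C8) rather than the branched C8'–H, and palladium diacetate dehydrogenates the silyl enol ether to the C7=C8 enone.

Step 22
Reactants: 29 (5R)-5-[(S)-(CD)(triethylsilyloxy)methyl]-2,3-dihydro-4H-pyran-4-one; 24 2-(AB)-4,4,5,5-tetramethyl-1,3,2-dioxaborolane
Product: 30 (2S,5R)-2-(AB)-5-[(S)-(CD)(triethylsilyloxy)methyl]oxan-4-one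
Conditions: [Rh(OH)((S)-BINAP)]2 (3 mol %), 1,4-dioxane/H2O (10:1), 50 °C
Reagents that add atoms: none
Why: Rhodium-catalysed asymmetric conjugate addition of an arylboron reagent to a cyclic enone (Hayashi–Miyaura reaction): insertion of the enone into the aryl–rhodium bond should occur on the face selected by (S)-BINAP, the sense that gives (S)-3-arylcyclohexanones, which sets C7 S with ring B trans to the C8' branch, also the diequatorial arrangement.

Step 23
Reactants: 30 (2S,5R)-2-(AB)-5-[(S)-(CD)(triethylsilyloxy)methyl]oxan-4-one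
Product: 32 (2R,5R)-2-(AB)-3-diazo-5-[(S)-(CD)(triethylsilyloxy)methyl]oxan-4-one, via trifluoroacetyl ketone 31 (not isolated)
Conditions: LiN(SiMe3)2, THF, −78 °C; CF3CO2CH2CF3; then MsN3, Et3N, H2O (1 equiv), MeCN, rt
Reagents that add atoms: methanesulfonyl azide, CS(=O)(=O)N=[N+]=[N-]
Why: Detrifluoroacetylative diazo transfer (Danheiser procedure): kinetic enolisation again takes the CH2 (C8), the trifluoroacetyl group activates that carbon for transfer of N2 and leaves as the sulfonyl amide.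

Step 24
Reactants: 32 (2R,5R)-2-(AB)-3-diazo-5-[(S)-(CD)(triethylsilyloxy)methyl]oxan-4-one
Product: 33 (2R,5R)-2-(AB)-3-diazo-5-[(S)-(CD)(hydroxy)methyl]oxan-4-one
Conditions: HF·pyridine, pyridine, THF, 0 °C
Reagents that add atoms: none
Why: Buffered HF should cleave the triethylsilyl ether much faster than the TBS, TBDPS and aryl TIPS ethers and leave the diazo ketone intact.

Step 25
Reactants: 33 (2R,5R)-2-(AB)-3-diazo-5-[(S)-(CD)(hydroxy)methyl]oxan-4-one
Product: 35 (3S,3aR,6S,6aS)-6-(AB)-3-(CD)-tetrahydro-1H,3H-furo[3,4-c]furan-1-one, via ketene 34 (not isolated)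
Conditions: hν (365 nm), dry MeCN (0.005 M), rt
Reagents that add atoms: none
Why: Irradiation expels N2 from the diazo ketone, whose C=N2 and C=O are held s-cis by the ring, with concerted 1,2-shift of C8' from the carbonyl carbon C9 to C8 (Wolff rearrangement), so the oxanone contracts to ring E carrying an exocyclic ketene C8=C9=O; the C7' hydroxyl on the neighbouring carbon then adds to the ketene carbon and the enol tautomerises. The closest known reaction type is the photochemical Wolff ring contraction of cyclic 2-diazo ketones, oxygen heterocycles included, with capture of the ketene by an alcohol. Ring E is closed by the 1,2-carbon shift that forms C8–C8', and ring F by 5-exo-dig addition of the hydroxyl oxygen to C9, which forms the C9–O bond as a lactone. C7, C8' and C7' are carried over unchanged because the migrating carbon keeps its configuration, and the new centre C8 is set by protonation of the enol, which can only deliver the cis-fused bicycle (a trans 5,5-fusion is too strained) and remains correctable α to the lactone carbonyl; since ring B is trans to the C8' branch in 33, both aryl groups should end up exo. The step needs rearrangement to win over O–H insertion and 1,2-hydride shift of a free carbene, and intramolecular ketene capture to win over intermolecular reactions: direct irradiation of an s-cis-locked diazo ketone without a metal catalyst favours the concerted shift, and the hydroxyl held three atoms from C9 together with high dilution favours lactonisation.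

Step 26
Reactants: 35 (3S,3aR,6S,6aS)-6-(AB)-3-(CD)-tetrahydro-1H,3H-furo[3,4-c]furan-1-one
Product: 37 (1S,3aR,4S,6aR)-1-(AB)-4-(CD)-tetrahydro-1H,3H-furo[3,4-c]furan, via lactol 36 (not isolated)
Conditions: i-Bu2AlH, CH2Cl2, −78 °C; aq. KNaC4H4O6; then Et3SiH, BF3·OEt2, CH2Cl2, −78 → −40 °C
Reagents that add atoms: none
Why: Reduction of the lactone to the lactol and ionic hydrogenation of its oxocarbenium ion turn C9 into CH2 without breaking the C9–O bond, and the low temperature is meant to keep the benzylic ether centres from ionising.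

## End-game

Step 27
Reactants: 37 (1S,3aR,4S,6aR)-1-(AB)-4-(CD)-tetrahydro-1H,3H-furo[3,4-c]furan
Product: 38 (1R,2S)-3-(tert-butyldiphenylsilyloxy)-1-G-2-{3-methoxy-4-(triisopropylsilyloxy)-5-[(1S,3aR,4S,6aR)-4-(CD)-tetrahydro-1H,3H-furo[3,4-c]furan-1-yl]phenyl}propan-1-ol
Conditions: HF·pyridine, pyridine, THF, 0 °C → rt
Reagents that add atoms: none
Why: Buffered HF should remove the secondary alkyl TBS ether while the primary TBDPS ethers and the aryl TIPS ethers, both far more stable to acidic fluoride, stay in place.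

Step 28
Reactants: 38 (1R,2S)-3-(tert-butyldiphenylsilyloxy)-1-G-2-{3-methoxy-4-(triisopropylsilyloxy)-5-[(1S,3aR,4S,6aR)-4-(CD)-tetrahydro-1H,3H-furo[3,4-c]furan-1-yl]phenyl}propan-1-ol
Product: 39 (2S)-3-(tert-butyldiphenylsilyloxy)-1-G-2-{3-methoxy-4-(triisopropylsilyloxy)-5-[(1S,3aR,4S,6aR)-4-(CD)-tetrahydro-1H,3H-furo[3,4-c]furan-1-yl]phenyl}propan-1-one
Conditions: Dess–Martin periodinane, NaHCO3, CH2Cl2, 0 °C → rt
Reagents that add atoms: none
Why: Dess–Martin oxidation of the benzylic carbinol under buffered, non-basic conditions, so that the α-aryl centre next to the new ketone should keep its configuration.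

Step 29
Reactants: 39 (2S)-3-(tert-butyldiphenylsilyloxy)-1-G-2-{3-methoxy-4-(triisopropylsilyloxy)-5-[(1S,3aR,4S,6aR)-4-(CD)-tetrahydro-1H,3H-furo[3,4-c]furan-1-yl]phenyl}propan-1-one
Product: 40 (2S)-3-hydroxy-1-(4-hydroxy-3-methoxyphenyl)-2-{2-hydroxy-3-methoxy-5-[(1S,3aR,4S,6aR)-4-[(2S,3S)-2-(4-hydroxy-3-methoxyphenyl)-3-(hydroxymethyl)-7-methoxy-2,3-dihydro-1-benzofuran-5-yl]tetrahydro-1H,3H-furo[3,4-c]furan-1-yl]phenyl}propan-1-one (CNP0174045.1)
Conditions: TBAF, AcOH (1:1), THF, 0 °C → rt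
Reagents that add atoms: none
Why: Fluoride-mediated global desilylation; the acetic acid buffer keeps the medium near neutral so that the α-aryl β-hydroxy ketone should neither epimerise nor eliminate and the phenolic cis-dihydrobenzofuran should not open.

## Compound list

1 | vanillin | COc1cc(C=O)ccc1O | starting material
2 | 3-methoxy-4-(triisopropylsilyloxy)benzaldehyde | COc1cc(C=O)ccc1O[Si](C(C)C)(C(C)C)C(C)C | intermediate
3 | [3-methoxy-4-(triisopropylsilyloxy)phenyl]methanol | COc1cc(CO)ccc1O[Si](C(C)C)(C(C)C)C(C)C | intermediate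
4 | 3-bromo-4-hydroxy-5-methoxybenzonitrile | COc1cc(C#N)cc(Br)c1O | starting material
5 | 3-bromo-5-methoxy-4-(G-methoxy)benzonitrile | COc1cc(C#N)cc(Br)c1OCc1ccc(O[Si](C(C)C)(C(C)C)C(C)C)c(OC)c1 | intermediate
6 | methyl 2-[5-cyano-3-methoxy-2-(G-methoxy)phenyl]acetate | COC(=O)Cc1cc(C#N)cc(OC)c1OCc1ccc(O[Si](C(C)C)(C(C)C)C(C)C)c(OC)c1 | intermediate
7 | methyl 2-[5-cyano-3-methoxy-2-(G-methoxy)phenyl]-2-diazoacetate | COC(=O)C(=[N+]=[N-])c1cc(C#N)cc(OC)c1OCc1ccc(O[Si](C(C)C)(C(C)C)C(C)C)c(OC)c1 | intermediate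
8 | methyl (2S,3R)-5-cyano-2-G-7-methoxy-2,3-dihydro-1-benzofuran-3-carboxylate (cis) | N#Cc1cc(OC)c2c(c1)[C@@H](C(=O)OC)[C@@H](c1ccc(O[Si](C(C)C)(C(C)C)C(C)C)c(OC)c1)O2 | intermediate
9 | (2S,3S)-2-G-3-(hydroxymethyl)-7-methoxy-2,3-dihydro-1-benzofuran-5-carbaldehyde | O=Cc1cc(OC)c2c(c1)[C@@H](CO)[C@@H](c1ccc(O[Si](C(C)C)(C(C)C)C(C)C)c(OC)c1)O2 | intermediate
10 | CD-carbaldehyde | O=Cc1cc(OC)c2c(c1)[C@@H](CO[Si](c1ccccc1)(c1ccccc1)C(C)(C)C)[C@@H](c1ccc(O[Si](C(C)C)(C(C)C)C(C)C)c(OC)c1)O2 | intermediate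
11 | 4-bromo-2-methoxyphenol | COc1cc(Br)ccc1O | starting material
12 | 4-bromo-2-iodo-6-methoxyphenol | COc1cc(Br)cc(I)c1O | intermediate
13 | (4-bromo-2-iodo-6-methoxyphenoxy)triisopropylsilane | COc1cc(Br)cc(I)c1O[Si](C(C)C)(C(C)C)C(C)C | intermediate
14 | tert-butyl 2-[5-bromo-3-methoxy-2-(triisopropylsilyloxy)phenyl]acetate | COc1cc(Br)cc(CC(=O)OC(C)(C)C)c1O[Si](C(C)C)(C(C)C)C(C)C | intermediate
15 | 2-[5-bromo-3-methoxy-2-(triisopropylsilyloxy)phenyl]acetic acid | COc1cc(Br)cc(CC(=O)O)c1O[Si](C(C)C)(C(C)C)C(C)C | intermediate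
16 | (R)-4-benzyl-1,3-oxazolidin-2-one | O=C1N[C@H](Cc2ccccc2)CO1 | starting material
17 | mixed anhydride of 15 with pivalic acid (not isolated) | COc1cc(Br)cc(CC(=O)OC(=O)C(C)(C)C)c1O[Si](C(C)C)(C(C)C)C(C)C | intermediate
18 | (4R)-4-benzyl-3-{2-[5-bromo-3-methoxy-2-(triisopropylsilyloxy)phenyl]acetyl}-1,3-oxazolidin-2-one | COc1cc(Br)cc(CC(=O)N2[C@H](Cc3ccccc3)COC2=O)c1O[Si](C(C)C)(C(C)C)C(C)C | intermediate
19 | dibutylboron Z-enolate of 18 (not isolated) | CCCCB(CCCC)O/C(=C\c1cc(Br)cc(OC)c1O[Si](C(C)C)(C(C)C)C(C)C)N1[C@H](Cc2ccccc2)COC1=O | intermediate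
20 | (4R)-4-benzyl-3-[(2R,3R)-2-[5-bromo-3-methoxy-2-(triisopropylsilyloxy)phenyl]-3-G-3-hydroxypropanoyl]-1,3-oxazolidin-2-one | COc1cc([C@H](O)[C@@H](c2cc(Br)cc(OC)c2O[Si](C(C)C)(C(C)C)C(C)C)C(=O)N2[C@H](Cc3ccccc3)COC2=O)ccc1O[Si](C(C)C)(C(C)C)C(C)C | intermediate
21 | (1R,2S)-2-[5-bromo-3-methoxy-2-(triisopropylsilyloxy)phenyl]-1-G-propane-1,3-diol | COc1cc([C@H](O)[C@H](CO)c2cc(Br)cc(OC)c2O[Si](C(C)C)(C(C)C)C(C)C)ccc1O[Si](C(C)C)(C(C)C)C(C)C | intermediate
22 | (1R,2S)-2-[5-bromo-3-methoxy-2-(triisopropylsilyloxy)phenyl]-3-(tert-butyldiphenylsilyloxy)-1-G-propan-1-ol | COc1cc([C@H](O)[C@H](CO[Si](c2ccccc2)(c2ccccc2)C(C)(C)C)c2cc(Br)cc(OC)c2O[Si](C(C)C)(C(C)C)C(C)C)ccc1O[Si](C(C)C)(C(C)C)C(C)C | intermediate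
23 | (1R,2S)-2-[5-bromo-3-methoxy-2-(triisopropylsilyloxy)phenyl]-1-(tert-butyldimethylsilyloxy)-3-(tert-butyldiphenylsilyloxy)-1-G-propane | COc1cc([C@H](O[Si](C)(C)C(C)(C)C)[C@H](CO[Si](c2ccccc2)(c2ccccc2)C(C)(C)C)c2cc(Br)cc(OC)c2O[Si](C(C)C)(C(C)C)C(C)C)ccc1O[Si](C(C)C)(C(C)C)C(C)C | intermediate
24 | 2-(AB)-4,4,5,5-tetramethyl-1,3,2-dioxaborolane | COc1cc([C@H](O[Si](C)(C)C(C)(C)C)[C@H](CO[Si](c2ccccc2)(c2ccccc2)C(C)(C)C)c2cc(B3OC(C)(C)C(C)(C)O3)cc(OC)c2O[Si](C(C)C)(C(C)C)C(C)C)ccc1O[Si](C(C)C)(C(C)C)C(C)C | intermediate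
25 | oxan-4-one (tetrahydro-4H-pyran-4-one) | O=C1CCOCC1 | starting material
26 | (3R)-3-[(S)-hydroxy(CD)methyl]oxan-4-one | O=C1CCOC[C@@H]1[C@H](O)c1cc(OC)c2c(c1)[C@@H](CO[Si](c1ccccc1)(c1ccccc1)C(C)(C)C)[C@@H](c1ccc(O[Si](C(C)C)(C(C)C)C(C)C)c(OC)c1)O2 | intermediate
27 | (3R)-3-[(S)-(CD)(triethylsilyloxy)methyl]oxan-4-one | O=C1CCOC[C@@H]1[C@H](O[Si](CC)(CC)CC)c1cc(OC)c2c(c1)[C@@H](CO[Si](c1ccccc1)(c1ccccc1)C(C)(C)C)[C@@H](c1ccc(O[Si](C(C)C)(C(C)C)C(C)C)c(OC)c1)O2 | intermediate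
28 | (3R)-3-[(S)-(CD)(triethylsilyloxy)methyl]-4-(trimethylsilyloxy)-3,6-dihydro-2H-pyran (not isolated) | C[Si](C)(C)OC1=CCOC[C@@H]1[C@H](O[Si](CC)(CC)CC)c1cc(OC)c2c(c1)[C@@H](CO[Si](c1ccccc1)(c1ccccc1)C(C)(C)C)[C@@H](c1ccc(O[Si](C(C)C)(C(C)C)C(C)C)c(OC)c1)O2 | intermediate
29 | (5R)-5-[(S)-(CD)(triethylsilyloxy)methyl]-2,3-dihydro-4H-pyran-4-one | O=C1C=COC[C@@H]1[C@H](O[Si](CC)(CC)CC)c1cc(OC)c2c(c1)[C@@H](CO[Si](c1ccccc1)(c1ccccc1)C(C)(C)C)[C@@H](c1ccc(O[Si](C(C)C)(C(C)C)C(C)C)c(OC)c1)O2 | intermediate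
30 | (2S,5R)-2-(AB)-5-[(S)-(CD)(triethylsilyloxy)methyl]oxan-4-one | COc1cc([C@H](O[Si](C)(C)C(C)(C)C)[C@H](CO[Si](c2ccccc2)(c2ccccc2)C(C)(C)C)c2cc([C@H]3OC[C@H]([C@H](O[Si](CC)(CC)CC)c4cc(OC)c5c(c4)[C@@H](CO[Si](c4ccccc4)(c4ccccc4)C(C)(C)C)[C@@H](c4ccc(O[Si](C(C)C)(C(C)C)C(C)C)c(OC)c4)O5)C(=O)C3)cc(OC)c2O[Si](C(C)C)(C(C)C)C(C)C)ccc1O[Si](C(C)C)(C(C)C)C(C)C | intermediate
31 | 3-(trifluoroacetyl) derivative of 30 (configuration at C3 open; not isolated) | COc1cc([C@H](O[Si](C)(C)C(C)(C)C)[C@H](CO[Si](c2ccccc2)(c2ccccc2)C(C)(C)C)c2cc([C@H]3OC[C@H]([C@H](O[Si](CC)(CC)CC)c4cc(OC)c5c(c4)[C@@H](CO[Si](c4ccccc4)(c4ccccc4)C(C)(C)C)[C@@H](c4ccc(O[Si](C(C)C)(C(C)C)C(C)C)c(OC)c4)O5)C(=O)C3C(=O)C(F)(F)F)cc(OC)c2O[Si](C(C)C)(C(C)C)C(C)C)ccc1O[Si](C(C)C)(C(C)C)C(C)C | intermediate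
32 | (2R,5R)-2-(AB)-3-diazo-5-[(S)-(CD)(triethylsilyloxy)methyl]oxan-4-one | COc1cc([C@H](O[Si](C)(C)C(C)(C)C)[C@H](CO[Si](c2ccccc2)(c2ccccc2)C(C)(C)C)c2cc([C@H]3OC[C@H]([C@H](O[Si](CC)(CC)CC)c4cc(OC)c5c(c4)[C@@H](CO[Si](c4ccccc4)(c4ccccc4)C(C)(C)C)[C@@H](c4ccc(O[Si](C(C)C)(C(C)C)C(C)C)c(OC)c4)O5)C(=O)C3=[N+]=[N-])cc(OC)c2O[Si](C(C)C)(C(C)C)C(C)C)ccc1O[Si](C(C)C)(C(C)C)C(C)C | intermediate
33 | (2R,5R)-2-(AB)-3-diazo-5-[(S)-(CD)(hydroxy)methyl]oxan-4-one | COc1cc([C@H](O[Si](C)(C)C(C)(C)C)[C@H](CO[Si](c2ccccc2)(c2ccccc2)C(C)(C)C)c2cc([C@H]3OC[C@H]([C@H](O)c4cc(OC)c5c(c4)[C@@H](CO[Si](c4ccccc4)(c4ccccc4)C(C)(C)C)[C@@H](c4ccc(O[Si](C(C)C)(C(C)C)C(C)C)c(OC)c4)O5)C(=O)C3=[N+]=[N-])cc(OC)c2O[Si](C(C)C)(C(C)C)C(C)C)ccc1O[Si](C(C)C)(C(C)C)C(C)C | intermediate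
34 | {(2R,4R)-2-(AB)-4-[(S)-(CD)(hydroxy)methyl]oxolan-3-ylidene}methanone, the ketene (not isolated) | COc1cc([C@H](O[Si](C)(C)C(C)(C)C)[C@H](CO[Si](c2ccccc2)(c2ccccc2)C(C)(C)C)c2cc([C@H]3OC[C@H]([C@H](O)c4cc(OC)c5c(c4)[C@@H](CO[Si](c4ccccc4)(c4ccccc4)C(C)(C)C)[C@@H](c4ccc(O[Si](C(C)C)(C(C)C)C(C)C)c(OC)c4)O5)C3=C=O)cc(OC)c2O[Si](C(C)C)(C(C)C)C(C)C)ccc1O[Si](C(C)C)(C(C)C)C(C)C | intermediate
35 | (3S,3aR,6S,6aS)-6-(AB)-3-(CD)-tetrahydro-1H,3H-furo[3,4-c]furan-1-one | COc1cc([C@H](O[Si](C)(C)C(C)(C)C)[C@H](CO[Si](c2ccccc2)(c2ccccc2)C(C)(C)C)c2cc([C@H]3OC[C@H]4[C@@H]3C(=O)O[C@@H]4c3cc(OC)c4c(c3)[C@@H](CO[Si](c3ccccc3)(c3ccccc3)C(C)(C)C)[C@@H](c3ccc(O[Si](C(C)C)(C(C)C)C(C)C)c(OC)c3)O4)cc(OC)c2O[Si](C(C)C)(C(C)C)C(C)C)ccc1O[Si](C(C)C)(C(C)C)C(C)C | intermediate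
36 | lactol of 35 (1-hydroxy compound, both anomers; not isolated) | COc1cc([C@H](O[Si](C)(C)C(C)(C)C)[C@H](CO[Si](c2ccccc2)(c2ccccc2)C(C)(C)C)c2cc([C@H]3OC[C@H]4[C@@H]3C(O)O[C@@H]4c3cc(OC)c4c(c3)[C@@H](CO[Si](c3ccccc3)(c3ccccc3)C(C)(C)C)[C@@H](c3ccc(O[Si](C(C)C)(C(C)C)C(C)C)c(OC)c3)O4)cc(OC)c2O[Si](C(C)C)(C(C)C)C(C)C)ccc1O[Si](C(C)C)(C(C)C)C(C)C | intermediate
37 | (1S,3aR,4S,6aR)-1-(AB)-4-(CD)-tetrahydro-1H,3H-furo[3,4-c]furan | COc1cc([C@H](O[Si](C)(C)C(C)(C)C)[C@H](CO[Si](c2ccccc2)(c2ccccc2)C(C)(C)C)c2cc([C@H]3OC[C@H]4[C@@H]3CO[C@@H]4c3cc(OC)c4c(c3)[C@@H](CO[Si](c3ccccc3)(c3ccccc3)C(C)(C)C)[C@@H](c3ccc(O[Si](C(C)C)(C(C)C)C(C)C)c(OC)c3)O4)cc(OC)c2O[Si](C(C)C)(C(C)C)C(C)C)ccc1O[Si](C(C)C)(C(C)C)C(C)C | intermediate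
38 | (1R,2S)-3-(tert-butyldiphenylsilyloxy)-1-G-2-{3-methoxy-4-(triisopropylsilyloxy)-5-[(1S,3aR,4S,6aR)-4-(CD)-tetrahydro-1H,3H-furo[3,4-c]furan-1-yl]phenyl}propan-1-ol | COc1cc([C@H](O)[C@H](CO[Si](c2ccccc2)(c2ccccc2)C(C)(C)C)c2cc([C@H]3OC[C@H]4[C@@H]3CO[C@@H]4c3cc(OC)c4c(c3)[C@@H](CO[Si](c3ccccc3)(c3ccccc3)C(C)(C)C)[C@@H](c3ccc(O[Si](C(C)C)(C(C)C)C(C)C)c(OC)c3)O4)cc(OC)c2O[Si](C(C)C)(C(C)C)C(C)C)ccc1O[Si](C(C)C)(C(C)C)C(C)C | intermediate
39 | (2S)-3-(tert-butyldiphenylsilyloxy)-1-G-2-{3-methoxy-4-(triisopropylsilyloxy)-5-[(1S,3aR,4S,6aR)-4-(CD)-tetrahydro-1H,3H-furo[3,4-c]furan-1-yl]phenyl}propan-1-one | COc1cc(C(=O)[C@H](CO[Si](c2ccccc2)(c2ccccc2)C(C)(C)C)c2cc([C@H]3OC[C@H]4[C@@H]3CO[C@@H]4c3cc(OC)c4c(c3)[C@@H](CO[Si](c3ccccc3)(c3ccccc3)C(C)(C)C)[C@@H](c3ccc(O[Si](C(C)C)(C(C)C)C(C)C)c(OC)c3)O4)cc(OC)c2O[Si](C(C)C)(C(C)C)C(C)C)ccc1O[Si](C(C)C)(C(C)C)C(C)C | intermediate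
40 | CNP0174045.1, (2S)-3-hydroxy-1-(4-hydroxy-3-methoxyphenyl)-2-{2-hydroxy-3-methoxy-5-[(1S,3aR,4S,6aR)-4-[(2S,3S)-2-(4-hydroxy-3-methoxyphenyl)-3-(hydroxymethyl)-7-methoxy-2,3-dihydro-1-benzofuran-5-yl]tetrahydro-1H,3H-furo[3,4-c]furan-1-yl]phenyl}propan-1-one | COc1cc(C(=O)[C@H](CO)c2cc([C@H]3OC[C@H]4[C@@H]3CO[C@@H]4c3cc(OC)c4c(c3)[C@@H](CO)[C@@H](c3ccc(O)c(OC)c3)O4)cc(OC)c2O)ccc1O | target

## Step count and risks

Total step count: 29. Longest linear sequence: 19 steps (steps 1–8, then 19–29); the ring A/B branch (steps 9–18) joins at step 22.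

Steps most likely to fail:

1. Step 25. The photogenerated species may behave as a free carbene (insertion into the neighbouring O–H bond or 1,2-hydride shift from C7) instead of rearranging, or the ketene may be consumed intermolecularly before the hydroxyl reaches it. The fallback sets out from 32, in which the C7' oxygen is still silylated, so no O–H bond lies near the carbene. Irradiation at 365 nm in methanol should give, by the classical Wolff ring contraction with solvent capture, the ring-contracted methyl oxolane-3-carboxylate F1. HF·pyridine then frees the C7' hydroxyl to give the hydroxy ester F2. Catalytic DBU in toluene at 60 °C should epimerise the ester-bearing carbon C8 and let only the cis isomer lactonise, which returns the route to 35.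

2. Step 19. Enamine addition to the electron-rich aldehyde may be slow and incomplete, with retro-aldol erosion of the diastereomer ratio. The fallback sets out from 25, which is converted to the silyl enol ether 4-(trimethylsilyloxy)-3,6-dihydro-2H-pyran F3 (TMSCl, Et3N, NaI, MeCN). Exchange with SiCl4 (Hg(OAc)2 cat.) gives the trichlorosilyl enol ether 4-(trichlorosilyloxy)-3,6-dihydro-2H-pyran F4. This is added to 10 under catalysis by a chiral stilbenediamine-derived phosphoramide (Lewis-base-catalysed aldol of the Denmark type; closed chair transition state at silicon, anti from the E-configured cyclic enolate). Aqueous NaHCO3 work-up returns the route to 26.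

3. Step 26. The Lewis acid may ionise one of the benzylic ether carbons (C7, C7' or C2 of the dihydrobenzofuran), causing epimerisation or reductive ring opening, or may strip silyl ethers. The fallback sets out from 35. Lawesson's reagent in toluene at 80 °C should give the thionolactone F5, and radical desulfurisation with Ph3SnH and AIBN in toluene at 80–100 °C reduces C=S to CH2 under neutral conditions and returns the route to 37.

## Further compounds

F1 | step 25 | methyl (2S,4R)-2-(AB)-4-[(S)-(CD)(triethylsilyloxy)methyl]oxolane-3-carboxylate (C3 epimers) | COc1cc([C@H](O[Si](C)(C)C(C)(C)C)[C@H](CO[Si](c2ccccc2)(c2ccccc2)C(C)(C)C)c2cc([C@H]3OC[C@H]([C@H](O[Si](CC)(CC)CC)c4cc(OC)c5c(c4)[C@@H](CO[Si](c4ccccc4)(c4ccccc4)C(C)(C)C)[C@@H](c4ccc(O[Si](C(C)C)(C(C)C)C(C)C)c(OC)c4)O5)C3C(=O)OC)cc(OC)c2O[Si](C(C)C)(C(C)C)C(C)C)ccc1O[Si](C(C)C)(C(C)C)C(C)C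
F2 | step 25 | methyl (2S,4R)-2-(AB)-4-[(S)-(CD)(hydroxy)methyl]oxolane-3-carboxylate (C3 epimers) | COc1cc([C@H](O[Si](C)(C)C(C)(C)C)[C@H](CO[Si](c2ccccc2)(c2ccccc2)C(C)(C)C)c2cc([C@H]3OC[C@H]([C@H](O)c4cc(OC)c5c(c4)[C@@H](CO[Si](c4ccccc4)(c4ccccc4)C(C)(C)C)[C@@H](c4ccc(O[Si](C(C)C)(C(C)C)C(C)C)c(OC)c4)O5)C3C(=O)OC)cc(OC)c2O[Si](C(C)C)(C(C)C)C(C)C)ccc1O[Si](C(C)C)(C(C)C)C(C)C
F3 | step 19 | 4-(trimethylsilyloxy)-3,6-dihydro-2H-pyran | C[Si](C)(C)OC1=CCOCC1
F4 | step 19 | 4-(trichlorosilyloxy)-3,6-dihydro-2H-pyran | Cl[Si](Cl)(Cl)OC1=CCOCC1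
F5 | step 26 | (3S,3aR,6S,6aS)-6-(AB)-3-(CD)-tetrahydro-1H,3H-furo[3,4-c]furan-1-thione | COc1cc([C@H](O[Si](C)(C)C(C)(C)C)[C@H](CO[Si](c2ccccc2)(c2ccccc2)C(C)(C)C)c2cc([C@H]3OC[C@H]4[C@@H]3C(=S)O[C@@H]4c3cc(OC)c4c(c3)[C@@H](CO[Si](c3ccccc3)(c3ccccc3)C(C)(C)C)[C@@H](c3ccc(O[Si](C(C)C)(C(C)C)C(C)C)c(OC)c3)O4)cc(OC)c2O[Si](C(C)C)(C(C)C)C(C)C)ccc1O[Si](C(C)C)(C(C)C)C(C)C
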